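**Retrosynthetic overview**
1. Target 27 ⇐ desilylation and retro-aldol ring expansion (De Mayo) of cyclobutane 25 ⇐ intramolecular [2+2] photocycloaddition of 24, which forms C2–C16 and C7–C8.
2. 24 ⇐ ester bond O24–C1 between cage tertiary alcohol 14 and acyl-ketene precursor 21, then a disiloxane bridge that fixes the C7 enol.
3. 14 ⇐ cage enone 12 (Luche reduction, silylation) ⇐ epoxide opening by a cyclopentane-1,3-dione ⇐ Claisen ring closure ⇐ magnesium-tethered Diels–Alder lactone 6 from dienol 4 and methyl acrylate.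
4. 21 ⇐ Claisen/Dieckmann annulation of the (S)-linalool-derived lactone ester 17 with a thioacetate enolate, then γ-methylation.
5. Ring order: cyclohexene → cyclopentanedione → oxabicyclo[2.2.2]octane; separately the six-membered trione; then γ-lactone and cyclobutane (hν); last the eight-membered ring by fragmentation.

Assumption: commercial (R)-but-3-yn-2-ol and (S)-(+)-linalool are taken as enantiopure. Atom labels used throughout: C1 lactone C=O, C2=C3(OH) enol, C4(Me), C5, C6(Me)(OH), C7 ketone, C8, C9(OH), C10, C11(OH), C12(Me)(O17), C13(Me), C14, C15(O24), C16.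

Step 1
Reactants: 1 (R)-but-3-yn-2-ol; 2 (E)-2-bromobut-2-ene
Product: 3 (2R,5E)-5-methylhept-5-en-3-yn-2-ol
Conditions: Pd(PPh3)4 (3 mol %), CuI (6 mol %), i-Pr2NH, THF, rt
Reagents that add atoms: none
Why: Sonogashira coupling of the free propargylic alcohol with the vinyl bromide keeps the (E) geometry and leaves the bought carbinol centre untouched.

Step 2
Reactants: 3 (2R,5E)-5-methylhept-5-en-3-yn-2-ol
Product: 4 (2R,3E,5E)-5-methylhepta-3,5-dien-2-ol
Conditions: NaAlH2(OCH2CH2OMe)2, THF, 0 °C to rt; aq. Rochelle salt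
Reagents that add atoms: none
Why: Hydroxyl-directed trans-hydroalumination of the propargylic alcohol gives the (3E) alkene and hence the (E,E)-diene.

Step 3
Reactants: 4 (2R,3E,5E)-5-methylhepta-3,5-dien-2-ol; 5 methyl acrylate
Product: 6 (3R,3aS,6S,7aR)-3,5,6-trimethyl-3a,6,7,7a-tetrahydro-2-benzofuran-1(3H)-one
Conditions: MeMgBr (1.0 equiv), toluene, 0 °C; then 5 (3 equiv), 60 °C
Reagents that add atoms: none
Why: Magnesium-alkoxide-tethered Diels–Alder reaction then lactonisation: the tether fixes the regiochemistry and the cis ring fusion, the (E,E)-diene puts C13–Me cis to C9, and the acrylate is expected to add anti to the C9 methyl with C9–H eclipsing the diene (allylic-strain model), so the bought centre sets C10, C13 and C15.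

Step 4
Reactants: 6 (3R,3aS,6S,7aR)-3,5,6-trimethyl-3a,6,7,7a-tetrahydro-2-benzofuran-1(3H)-one
Product: 7 (3R,3aR,6S,7aS)-7a-hydroxy-3,5,6-trimethyl-3a,6,7,7a-tetrahydro-2-benzofuran-1(3H)-one
Conditions: KN(SiMe3)2, THF, −78 °C; O2, P(OEt)3
Reagents that add atoms: dioxygen O=O
Why: Lactone enolate oxidation can only give the cis-fused α-hydroxy lactone, which places the C15 oxygen trans to C9.

Step 5
Reactants: 7 (3R,3aR,6S,7aS)-7a-hydroxy-3,5,6-trimethyl-3a,6,7,7a-tetrahydro-2-benzofuran-1(3H)-one
Product: 8 (1S,2R,5S)-1-hydroxy-2-[(1R)-1-hydroxyethyl]-N-methoxy-N,4,5-trimethylcyclohex-3-ene-1-carboxamide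
Conditions: MeNH(OMe)·HCl, AlMe3, CH2Cl2, 0 °C to rt
Reagents that add atoms: N,O-dimethylhydroxylamine hydrochloride CNOC.Cl
Why: Weinreb aminolysis opens the γ-lactone and frees the C9 carbinol without touching any stereocentre.

Step 6
Reactants: 8 (1S,2R,5S)-1-hydroxy-2-[(1R)-1-hydroxyethyl]-N-methoxy-N,4,5-trimethylcyclohex-3-ene-1-carboxamide
Product: 9 (1S,2S,5S)-2-acetyl-1-hydroxy-N-methoxy-N,4,5-trimethylcyclohex-3-ene-1-carboxamide
Conditions: Dess–Martin periodinane, NaHCO3, CH2Cl2, 0 °C to rt
Reagents that add atoms: none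
Why: Dess–Martin oxidation of the only secondary alcohol gives the methyl ketone (C9=O, C8H3); the relay centre C9 is no longer needed.

Step 7
Reactants: 9 (1S,2S,5S)-2-acetyl-1-hydroxy-N-methoxy-N,4,5-trimethylcyclohex-3-ene-1-carboxamide
Product: 10 (3aS,6S,7aS)-7a-hydroxy-5,6-dimethyl-3a,6,7,7a-tetrahydro-1H-indene-1,3(2H)-dione
Conditions: LiN(SiMe3)2 (3.3 equiv), THF, −78 to 0 °C; aq. NH4Cl
Reagents that add atoms: none
Why: Intramolecular Claisen (Dieckmann-type) acylation of the methyl ketone enolate by the Weinreb amide closes the cyclopentane-1,3-dione; only the cis-disposed C10 epimer can cyclise.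

Step 8
Reactants: 10 (3aS,6S,7aS)-7a-hydroxy-5,6-dimethyl-3a,6,7,7a-tetrahydro-1H-indene-1,3(2H)-dione
Product: 12 cage enone (vinylogous ester C9(=O)–C8=C16–O17–C12 with free C11–OH and C15–OH), via epoxy dione 11 (not isolated)
Conditions: mCPBA, CH2Cl2, 0 °C; then TsOH·H2O (5 mol %), rt
Reagents that add atoms: 3-chloroperoxybenzoic acid OOC(=O)c1cccc(Cl)c1
Why: Prilezhaev epoxidation on the convex face syn to C15–OH, then 6-exo opening of the epoxide at tertiary C12 by the dione oxygen on C16 with inversion, builds the 2-oxabicyclo[2.2.2]octane and sets C11 and C12.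

Step 9
Reactants: 12 cage enone
Product: 13 cage triol (C9–OH allylic to the C8=C16 enol ether)
Conditions: NaBH4, CeCl3·7H2O, MeOH, −78 °C; NaHCO3 work-up
Reagents that add atoms: none
Why: Luche 1,2-reduction delivers hydride from the open C10–H/C15–OH face, so the C9 hydroxyl ends on the concave cage face as in the target.

Step 10
Reactants: 13 cage triol
Product: 14 cage alcohol (C9 and C11 triethylsilyl ethers with free tertiary C15–OH)
Conditions: Et3SiCl, imidazole, DMF, 0 °C
Reagents that add atoms: chlorotriethylsilane CC[Si](Cl)(CC)CC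
Why: Silylation takes the two secondary hydroxyls and leaves the hindered tertiary C15–OH free for the ester tether.

Step 11
Reactants: 15 (S)-(+)-linalool
Product: 17 methyl (2S)-2-methyl-5-oxooxolane-2-carboxylate, via hydroxy diester 16 (not isolated)
Conditions: O3, NaOH, MeOH/CH2Cl2, −78 °C; then HCl, toluene, 50 °C
Reagents that add atoms: ozone [O-][O+]=O; methanol CO
Why: Ester-forming ozonolysis of both alkenes followed by acid lactonisation leaves the bought quaternary carbinol (C6) untouched.

Step 12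
Reactants: 17 methyl (2S)-2-methyl-5-oxooxolane-2-carboxylate; 18 S-tert-butyl thioacetate
Product: 20 S-tert-butyl (3S)-3-methyl-2,6-dioxo-3-(trimethylsilyloxy)cyclohexane-1-carbothioate (enol form), via hydroxy trione dilithium salt 19 (not isolated)
Conditions: 18 (2.2 equiv), LiN(i-Pr)2 (2.3 equiv), THF, −78 to 0 °C; then Me3SiCl, −78 °C to rt; pH 7 work-up
Reagents that add atoms: chlorotrimethylsilane C[Si](C)(C)Cl
Why: Crossed Claisen condensation then Dieckmann closure joins the thioacetate carbon to both acyl carbons of 17 (either order gives the same ring), and the tertiary alkoxide is trapped as its silyl ether.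

Step 13
Reactants: 20 S-tert-butyl (3S)-3-methyl-2,6-dioxo-3-(trimethylsilyloxy)cyclohexane-1-carbothioate
Product: 21 S-tert-butyl (3S,5S)-3,5-dimethyl-2,6-dioxo-3-(trimethylsilyloxy)cyclohexane-1-carbothioate (enol form)
Conditions: LiN(i-Pr)2 (2.2 equiv), THF, −78 to −40 °C; MeI (1.05 equiv), −78 °C
Reagents that add atoms: iodomethane CI
Why: γ-Alkylation of the dianion occurs at C4 anti to the pseudo-axial C6 silyloxy group, giving the cis-dimethyl isomer with both methyls pseudo-equatorial, so the bought C6 sets C4.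

Step 14
Reactants: 14 cage alcohol; 21 S-tert-butyl (3S,5S)-3,5-dimethyl-2,6-dioxo-3-(trimethylsilyloxy)cyclohexane-1-carbothioate
Product: 22 C15 ester of 14 with the trione acid of 21 (triethylammonium enolate, used crude)
Conditions: AgOCOCF3, Et3N, THF, 0 °C to rt
Reagents that add atoms: none
Why: Thiophilic silver activation of the β-keto thioester gives a diacylketene that acylates the hindered tertiary alcohol, and the amine keeps the acid-labile enol ether away from the acidic trione.

Step 15
Reactants: 22 C15 trione ester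
Product: 24 photosubstrate (C6–O and C7 enol–O bridged by tetraisopropyldisiloxane), via desilylated alcohol 23 (not isolated)
Conditions: K2CO3 (cat.), MeOH, 0 °C; then (i-Pr2SiCl)2O, AgOSO2CF3, 2,6-lutidine, CH2Cl2, −40 to 0 °C
Reagents that add atoms: 1,3-dichloro-1,1,3,3-tetraisopropyldisiloxane CC(C)[Si](Cl)(C(C)C)O[Si](Cl)(C(C)C)C(C)C
Why: Methanolysis removes the trimethylsilyl ether, and the disiloxane can only bridge the C6 hydroxyl to the adjacent C7 enol oxygen (seven-membered ring), which fixes the enol as C2=C7 and leaves C3 as the ketone.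

Step 16
Reactants: 24 photosubstrate
Product: 25 cyclobutane photoadduct (new bonds C2–C16 and C7–C8)
Conditions: hν (365 nm), degassed CH2Cl2, 0.005 M, 0 °C
Reagents that add atoms: none
Why: Proposed new method: an intramolecular De Mayo-type [2+2] photocycloaddition of a silyl-locked 2-(alkoxycarbonyl)cyclohexane-1,3-dione enol ether onto an enol ether tethered through the ester; triplet excitation of the β-silyloxy enone, 1,5-closure of C2 onto C16 (rule of five, forming the γ-lactone) and collapse of the 1,4-biradical at C7–C8 on the lactone face of the cyclopentene set C16 and C8, the tether allowing only the enone face anti to the pseudo-axial C6–O–Si; the closest known reactions are the De Mayo reaction and intramolecular enone–alkene photocycloadditions followed by fragmentation.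

Step 17
Reactants: 25 cyclobutane photoadduct
Product: 27 target CNP0115071.1, via cyclobutanol 26 (not isolated)
Conditions: HF·pyridine, pyridine, THF, 0 °C to rt
Reagents that add atoms: none
Why: Fluoride removes all silyl groups and the freed C7 cyclobutanol undergoes retro-aldol cleavage of C2–C7 (De Mayo fragmentation), giving the eight-membered 1,5-diketone, whose C3 carbonyl enolises towards the lactone.

**Compound list**
1 | (R)-but-3-yn-2-ol | C[C@H](C#C)O | starting material
2 | (E)-2-bromobut-2-ene | C/C=C(/Br)C | starting material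
3 | (2R,5E)-5-methylhept-5-en-3-yn-2-ol | C[C@@H](O)C#C/C(C)=C/C | intermediate
4 | (2R,3E,5E)-5-methylhepta-3,5-dien-2-ol | C[C@@H](O)/C=C/C(C)=C/C | intermediate
5 | methyl acrylate | C=CC(=O)OC | starting material
6 | (3R,3aS,6S,7aR)-3,5,6-trimethyl-3a,6,7,7a-tetrahydro-2-benzofuran-1(3H)-one | C[C@H]1OC(=O)[C@@H]2C[C@H](C)C(C)=C[C@H]12 | intermediate
7 | (3R,3aR,6S,7aS)-7a-hydroxy-3,5,6-trimethyl-3a,6,7,7a-tetrahydro-2-benzofuran-1(3H)-one | C[C@H]1OC(=O)[C@]2(O)C[C@H](C)C(C)=C[C@H]12 | intermediate
8 | (1S,2R,5S)-1-hydroxy-2-[(1R)-1-hydroxyethyl]-N-methoxy-N,4,5-trimethylcyclohex-3-ene-1-carboxamide | CON(C)C(=O)[C@]1(O)C[C@H](C)C(C)=C[C@@H]1[C@@H](C)O | intermediate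
9 | (1S,2S,5S)-2-acetyl-1-hydroxy-N-methoxy-N,4,5-trimethylcyclohex-3-ene-1-carboxamide | CON(C)C(=O)[C@]1(O)C[C@H](C)C(C)=C[C@@H]1C(C)=O | intermediate
10 | (3aS,6S,7aS)-7a-hydroxy-5,6-dimethyl-3a,6,7,7a-tetrahydro-1H-indene-1,3(2H)-dione | O=C1CC(=O)[C@]2(O)C[C@H](C)C(C)=C[C@H]12 | intermediate
11 | C11–C12 epoxide of 10 (oxygen syn to C15–OH) | O=C1CC(=O)[C@]2(O)C[C@H](C)[C@@]3(C)O[C@H]3[C@H]12 | intermediate
12 | cage enone: 3-alkoxycyclopent-2-enone with O17 bridging C16 and C12; C11–OH, C15–OH; C10, C11, C12, C13, C15 as in the target | O=C1C=C2O[C@]3(C)[C@@H](O)[C@H]1[C@@]2(O)C[C@@H]3C | intermediate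
13 | cage triol: C9 alcohol of 12, C9 as in the target | O[C@@H]1C=C2O[C@]3(C)[C@@H](O)[C@H]1[C@@]2(O)C[C@@H]3C | intermediate
14 | C9,C11-bis(triethylsilyl) ether of 13 | CC[Si](CC)(CC)O[C@@H]1C=C2O[C@]3(C)[C@@H](O[Si](CC)(CC)CC)[C@H]1[C@@]2(O)C[C@@H]3C | intermediate
15 | (S)-(+)-linalool | C=C[C@@](C)(O)CCC=C(C)C | starting material
16 | dimethyl (2S)-2-hydroxy-2-methylpentanedioate | COC(=O)CC[C@](C)(O)C(=O)OC | intermediate
17 | methyl (2S)-2-methyl-5-oxooxolane-2-carboxylate | COC(=O)[C@]1(C)CCC(=O)O1 | intermediate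
18 | S-tert-butyl thioacetate | CC(=O)SC(C)(C)C | starting material
19 | S-tert-butyl (3S)-3-hydroxy-3-methyl-2,6-dioxocyclohexane-1-carbothioate (enol form, present as dilithium salt) | CC(C)(C)SC(=O)C1=C(O)CC[C@](C)(O)C1=O | intermediate
20 | S-tert-butyl (3S)-3-methyl-2,6-dioxo-3-(trimethylsilyloxy)cyclohexane-1-carbothioate (enol form) | CC(C)(C)SC(=O)C1=C(O)CC[C@](C)(O[Si](C)(C)C)C1=O | intermediate
21 | S-tert-butyl (3S,5S)-3,5-dimethyl-2,6-dioxo-3-(trimethylsilyloxy)cyclohexane-1-carbothioate (enol form) | CC(C)(C)SC(=O)C1=C(O)[C@@H](C)C[C@](C)(O[Si](C)(C)C)C1=O | intermediate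
22 | C15 ester of 14 with the trione acid of 21 (C6–OSiMe3) | CC[Si](CC)(CC)O[C@@H]1C=C2O[C@]3(C)[C@@H](O[Si](CC)(CC)CC)[C@H]1[C@@]2(OC(=O)C4=C(O)[C@@H](C)C[C@](C)(O[Si](C)(C)C)C4=O)C[C@@H]3C | intermediate
23 | 22 with free C6–OH | CC[Si](CC)(CC)O[C@@H]1C=C2O[C@]3(C)[C@@H](O[Si](CC)(CC)CC)[C@H]1[C@@]2(OC(=O)C4=C(O)[C@@H](C)C[C@](C)(O)C4=O)C[C@@H]3C | intermediate
24 | photosubstrate: 23 with C6–O and C7 enol–O bridged by tetraisopropyldisiloxane (C2=C7, C3=O) | CC[Si](CC)(CC)O[C@@H]1C=C2O[C@]3(C)[C@@H](O[Si](CC)(CC)CC)[C@H]1[C@@]2(OC(=O)C4=C5O[Si](C(C)C)(C(C)C)O[Si](C(C)C)(C(C)C)O[C@@]5(C)C[C@H](C)C4=O)C[C@@H]3C | intermediate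
25 | cyclobutane photoadduct (C2–C16, C7–C8; all ring fusions cis) | CC[Si](CC)(CC)O[C@@H]1[C@@H]2[C@@]35O[C@]4(C)[C@@H](O[Si](CC)(CC)CC)[C@H]1[C@@]5(OC(=O)[C@@]36C(=O)[C@@H](C)C[C@]7(C)O[Si](C(C)C)(C(C)C)O[Si](C(C)C)(C(C)C)O[C@]267)C[C@@H]4C | intermediate
26 | fully desilylated cyclobutanol of 25 | O[C@@H]1[C@@H]2[C@@]35O[C@]4(C)[C@@H](O)[C@H]1[C@@]5(OC(=O)[C@@]36C(=O)[C@@H](C)C[C@](C)(O)[C@@]26O)C[C@@H]4C | intermediate
27 | CNP0115071.1 | C[C@H]1C[C@](C)(O)C(=O)[C@@H]2[C@@H](O)[C@H]3[C@H](O)[C@@]4(C)O[C@@]25/C(=C\1O)C(=O)O[C@@]35C[C@@H]4C | target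

**Step count.** 17 steps in total. The longest linear sequence is 14 steps (steps 1–10, then 14–17); steps 11–13 make the second fragment.

**Three steps most likely to fail**

Step 16 (the proposed photocycloaddition). It must close a cyclobutane that carries three fully substituted carbons, and the triplet may decay or the biradical may revert instead. The fallback sets out from 24 and comes back at 25: a ground-state stepwise [2+2] promoted by EtAlCl2 (or HNTf2) in CH2Cl2 at −78 °C. This is the known Lewis-acid Mukaiyama–Michael addition of an enol ether carbon (C8) to a doubly activated alkene (C7), followed by closure of the C2 enolate onto the C16 oxocarbenium ion. It gives the same cyclobutane and makes no new compound (F0).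

Step 14 (acyl-ketene esterification of the hindered tertiary alcohol). Trapping may be slow next to the acid-sensitive enol ether. The fallback sets out from 14 and comes back at 22 by building the trione ring on the cage instead of transferring it. Acetylation (Ac2O, DMAP, Et3N) gives the C15 acetate of 14, F2. Its lithium enolate (LiN(SiMe3)2) is condensed with lactone ester 17 in the same Claisen/Dieckmann sequence as step 12 and quenched with Me3SiCl to give the C4-desmethyl analogue of 22, F3. γ-Methylation (LiN(i-Pr)2, MeI) as in step 13 then gives 22.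

Step 3 (magnesium-templated Diels–Alder). A secondary dienol with a substituted diene terminus may react sluggishly or with low facial selectivity, and the facial sense rests on a model. The fallback sets out from 4 and comes back at 6 with a covalent tether: acryloyl chloride and Et3N give (2R,3E,5E)-5-methylhepta-3,5-dien-2-yl acrylate, F1, which undergoes a thermal intramolecular Diels–Alder reaction (toluene, BHT, 170 °C) directly to the cis-lactone 6. If the facial sense proved opposite to the model, the enantiomer of 1 would be used.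

**Further compounds**
F0 | step 16 | none | none
F1 | step 3 | (2R,3E,5E)-5-methylhepta-3,5-dien-2-yl acrylate | C=CC(=O)O[C@H](C)/C=C/C(C)=C/C
F2 | step 14 | C15 acetate of 14 | CC[Si](CC)(CC)O[C@@H]1C=C2O[C@]3(C)[C@@H](O[Si](CC)(CC)CC)[C@H]1[C@@]2(OC(C)=O)C[C@@H]3C
F3 | step 14 | C4-desmethyl analogue of 22 | CC[Si](CC)(CC)O[C@@H]1C=C2O[C@]3(C)[C@@H](O[Si](CC)(CC)CC)[C@H]1[C@@]2(OC(=O)C4=C(O)CC[C@](C)(O[Si](C)(C)C)C4=O)C[C@@H]3C
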